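**Retrosynthetic overview**

1. The nitrogen ring is closed last: the C1–C8a bond comes from a Bischler–Napieralski cyclization of the N-acetyl derivative of a (2S)-1-aryl-2-aminopropane.
2. Key disconnection: the carbocycle C4a–C5–C6–C7–C8–C8a of the isoquinoline is a meta-dioxygenated ring (O on C6 and C8, H on C7) with the naphthyl group on C5 beside oxygenated C6 and the side chain on C4a. A vinylketene (C6, C8a, C4a, C5) and methoxyethyne (C7, C8) assemble exactly this pattern, so the ring is grown on the naphthalene and the crowded C5–C1' bond is never made by coupling.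
3. The vinylketene comes from an (E)-alkenyl diazomethyl ketone. This is made by diazo transfer to a methyl enone, which arises from N-Boc (S)-5-methylpyrrolidin-2-one by aldol condensation with the naphthaldehyde and ring opening with MeLi; the lactam stereocentre becomes C3.
4. The naphthaldehyde comes from a benzamide by directed metalation–allylation, anionic annulation, O-methylation, bromination and formylation at C1'.
5. Ring order: second naphthalene ring, then the resorcinol ring (key step), then the nitrogen ring.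

Key step: step 13

Remark on the chemistry: the target structure defines only C3 (S) and leaves the C5–C1' axis open, so the route is planned to give the (3S) compound as a pair of atropo-diastereomers, separable by chromatography at the end if one axial form is wanted; (5S)-5-methylpyrrolidin-2-one is taken as a purchasable chiral lactam.

**Route**

Step 1
Reactants: 1 N,N-diethyl-2-methoxybenzamide; 2 3-bromo-2-methylpropene
Product: 5 N,N-diethyl-2-methoxy-6-(2-methylprop-2-en-1-yl)benzamide, via aryllithium 3 (not isolated), via arylmagnesium bromide 4 (not isolated)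
Conditions: s-BuLi, TMEDA, THF, −78 °C; MgBr2·OEt2, −78 °C to rt; then 2, −78 °C to rt
Reagents that add atoms: none
Why: Directed ortho-metalation, in which the diethylamide outranks the methoxy group and sends lithium to C6, followed by transmetalation to a less basic arylmagnesium species that is allylated without deprotonating the doubly activated benzylic position of the product; the methallyl unit is symmetric, so SN2 and SN2' attack give the same compound.

Step 2
Reactants: 5 N,N-diethyl-2-methoxy-6-(2-methylprop-2-en-1-yl)benzamide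
Product: 8 8-methoxy-3-methylnaphthalen-1-ol, via allyllithium 6 (not isolated), via naphthalenone 7 (not isolated)
Conditions: LiN(i-Pr)2 (2.2 equiv), THF, −78 °C to rt; aq. NH4Cl
Reagents that add atoms: none
Why: Anionic ring annulation of an ortho-allyl benzamide, in which the benzylic allylic anion acylates the neighbouring amide through its terminal carbon (six-membered ring, loss of diethylamide) and the resulting naphthalenone tautomerizes to the naphthol with OH on C1, methyl on C3 and methoxy on C8.

Step 3
Reactants: 8 8-methoxy-3-methylnaphthalen-1-ol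
Product: 9 1,8-dimethoxy-3-methylnaphthalene
Conditions: MeI, K2CO3, acetone, reflux
Reagents that add atoms: iodomethane, CI
Why: Williamson ether synthesis on the naphthol, whose hydrogen bond to the peri methoxy group only slows the alkylation and is overcome by heating.

Step 4
Reactants: 9 1,8-dimethoxy-3-methylnaphthalene
Product: 10 1-bromo-4,5-dimethoxy-2-methylnaphthalene
Conditions: NBS (1.0 equiv), MeCN, 0 °C to rt
Reagents that add atoms: N-bromosuccinimide, O=C1CCC(=O)N1Br
Why: Electrophilic aromatic bromination should occur at the position para to a methoxy group that is also activated by the ortho methyl group, which makes the methyl-bearing ring the more nucleophilic of the two.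

Step 5
Reactants: 10 1-bromo-4,5-dimethoxy-2-methylnaphthalene
Product: 13 4,5-dimethoxy-2-methylnaphthalene-1-carbaldehyde, via naphthyllithium 11 (not isolated), via lithium hemiaminolate 12 (not isolated)
Conditions: n-BuLi, THF, −78 °C; DMF, −78 °C to rt; aq. NH4Cl
Reagents that add atoms: N,N-dimethylformamide, CN(C)C=O
Why: Bromine–lithium exchange is faster than any deprotonation and the hindered aryllithium is formylated by DMF through a tetrahedral adduct that releases the aldehyde only on work-up (Bouveault-type formylation).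

Step 6
Reactants: 14 (5S)-5-methylpyrrolidin-2-one
Product: 15 tert-butyl (2S)-2-methyl-5-oxopyrrolidine-1-carboxylate
Conditions: Boc2O, DMAP (cat.), Et3N, CH2Cl2, rt
Reagents that add atoms: di-tert-butyl dicarbonate, CC(C)(C)OC(=O)OC(=O)OC(C)(C)C
Why: DMAP-catalysed N-acylation of the lactam removes the acidic N–H before enolate formation and turns the ring carbonyl into an imide-type electrophile for the later ring opening, without touching the stereocentre.

Step 7
Reactants: 15 tert-butyl (2S)-2-methyl-5-oxopyrrolidine-1-carboxylate; 13 4,5-dimethoxy-2-methylnaphthalene-1-carbaldehyde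
Product: 17 tert-butyl (5S)-3-[(4,5-dimethoxy-2-methylnaphthalen-1-yl)(hydroxy)methyl]-5-methyl-2-oxopyrrolidine-1-carboxylate, via lithium enolate 16 (not isolated)
Conditions: LiN(SiMe3)2, THF, −78 °C; then 13, −78 °C; aq. NH4Cl
Reagents that add atoms: none
Why: Aldol addition of the lithium enolate of an N-acyl lactam to a non-enolizable aldehyde; the two new stereocentres (C3 and the carbinol carbon) form as a mixture that does not matter because both are removed in step 8, and C5 is not alpha to the carbonyl and cannot epimerize.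

Step 8
Reactants: 17 tert-butyl (5S)-3-[(4,5-dimethoxy-2-methylnaphthalen-1-yl)(hydroxy)methyl]-5-methyl-2-oxopyrrolidine-1-carboxylate
Product: 19 tert-butyl (3E,5S)-3-[(4,5-dimethoxy-2-methylnaphthalen-1-yl)methylidene]-5-methyl-2-oxopyrrolidine-1-carboxylate, via mesylate 18 (not isolated)
Conditions: MsCl, Et3N, CH2Cl2, 0 °C; then DBU, rt
Reagents that add atoms: none
Why: Mesylation and DBU-induced E1cB elimination give the conjugated arylidene lactam, and the E isomer, with the bulky naphthyl group trans to the ring carbonyl, is the favoured outcome of such aldol condensations.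

Step 9
Reactants: 19 tert-butyl (3E,5S)-3-[(4,5-dimethoxy-2-methylnaphthalen-1-yl)methylidene]-5-methyl-2-oxopyrrolidine-1-carboxylate
Product: 21 tert-butyl N-[(2S,4E)-4-acetyl-5-(4,5-dimethoxy-2-methylnaphthalen-1-yl)pent-4-en-2-yl]carbamate, via lithium hemiaminolate 20 (not isolated)
Conditions: MeLi (1.1 equiv), THF, −78 °C; AcOH quench at −78 °C
Reagents that add atoms: methyllithium, [Li]C
Why: Acyl substitution of an N-Boc lactam by an organolithium, in which the hard nucleophile adds 1,2 to the carbamate-activated ring carbonyl (the beta carbon is shielded by the twisted naphthyl group) and the tetrahedral lithium alkoxide opens to the methyl ketone only on protonation, so a second addition is avoided and both alkene geometry and configuration are kept.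

Step 10
Reactants: 21 tert-butyl N-[(2S,4E)-4-acetyl-5-(4,5-dimethoxy-2-methylnaphthalen-1-yl)pent-4-en-2-yl]carbamate
Product: 22 di-tert-butyl N-[(2S,4E)-4-acetyl-5-(4,5-dimethoxy-2-methylnaphthalen-1-yl)pent-4-en-2-yl]imidodicarbonate
Conditions: Boc2O (3 equiv), DMAP, MeCN, rt to 40 °C
Reagents that add atoms: di-tert-butyl dicarbonate, CC(C)(C)OC(=O)OC(=O)OC(C)(C)C
Why: DMAP-catalysed tert-butoxycarbonylation of the carbamate N–H gives the imidodicarbonate, so that no N–H is left for the enolate chemistry of step 11 or for addition to the ketene in step 13.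

Step 11
Reactants: 22 di-tert-butyl N-[(2S,4E)-4-acetyl-5-(4,5-dimethoxy-2-methylnaphthalen-1-yl)pent-4-en-2-yl]imidodicarbonate
Product: 24 di-tert-butyl N-[(2S,4E)-4-(2-diazoacetyl)-5-(4,5-dimethoxy-2-methylnaphthalen-1-yl)pent-4-en-2-yl]imidodicarbonate, via trifluoroacetyl diketone 23 (not isolated)
Conditions: LiN(SiMe3)2, THF, −78 °C; CF3CO2CH2CF3, −78 °C; aq. HCl wash; then MsN3, Et3N, H2O (1 equiv), MeCN, rt
Reagents that add atoms: methanesulfonyl azide, CS(=O)(=O)N=[N+]=[N-]
Why: Detrifluoroacetylative diazo transfer, in which kinetic deprotonation of the acetyl methyl group and Claisen-type trifluoroacetylation give an activated 1,3-diketone that accepts the diazo group and loses the trifluoroacetyl group, so that no conjugated acyl derivative is exposed to diazomethane and its dipolar addition to the alkene.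

Step 12
Reactants: 25 chloroacetaldehyde dimethyl acetal
Product: 28 methoxyethyne, via 1-chloro-2-methoxyethene 26 (not isolated), via sodium methoxyethynide 27 (not isolated)
Conditions: NaNH2 (3 equiv), liq. NH3, −33 °C; cold sat. aq. NaCl, −70 °C; distillation into a −78 °C trap
Reagents that add atoms: none
Why: Two base-induced eliminations (methanol, then hydrogen chloride) give the alkoxyalkyne, which is held as its sodium acetylide until the aqueous quench, the standard preparation of volatile alkoxyethynes.

Step 13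
Reactants: 24 di-tert-butyl N-[(2S,4E)-4-(2-diazoacetyl)-5-(4,5-dimethoxy-2-methylnaphthalen-1-yl)pent-4-en-2-yl]imidodicarbonate; 28 methoxyethyne
Product: 33 di-tert-butyl N-[(2S)-1-[2-(4,5-dimethoxy-2-methylnaphthalen-1-yl)-3-hydroxy-5-methoxyphenyl]propan-2-yl]imidodicarbonate, via vinylketene 29 (not isolated), via cyclobutenone 30 (not isolated), via dienylketene 31 (not isolated), via cyclohexadienone 32 (not isolated)
Conditions: 28 (4 equiv), degassed ClCH2CH2Cl (0.05 M), hν 254 nm (low-pressure Hg lamps, sealed quartz tube), 10–20 °C; then 80 °C in the sealed tube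
Reagents that add atoms: none
Why: Light expels N2 from 24 and the alkenyl group migrates (Wolff rearrangement) to give vinylketene 29, which takes up the electron-rich alkyne 28 in a [2+2] cycloaddition that closes the transient four-membered ring of 30; at 80 °C this ring opens reversibly by a conrotatory four-electron electrocyclic reaction to dienylketene 31, and the one ring that is kept, the benzene ring C4a–C5–C6–C7–C8–C8a, closes by a thermal disrotatory six-electron electrocyclization between the ketene carbon (C6) and the naphthyl-bearing alkene terminus (C5), after which dienone 32 tautomerizes to phenol 33. The closest known reaction type is the Danheiser benzannulation in its photochemical Wolff variant, in which alkenyl diazomethyl ketones are combined with heteroatom-substituted alkynes. No stereocentre is created that persists: the sp3 centres of 30 and 32 disappear on ring opening and aromatization, the (S)-centre is remote and untouched, and the new C5–C1' axis forms without control as a pair of atropo-diastereomers. The selectivity that matters is the regiochemistry of the [2+2] step, which the polarity of the alkoxyalkyne secures: its nucleophilic unsubstituted carbon bonds to the electrophilic ketene carbon, so that hydrogen ends on C7 and the methoxy group on C8, meta to the new hydroxyl group. The E alkene of 24 places the naphthyl group on the outer side of the triene terminus, a Z isomer formed by photoisomerization would converge on the same phenol because C5 becomes aromatic, and closure of the ketene onto the naphthalene is excluded because both positions next to C1' are substituted. The imidodicarbonate nitrogen has no N–H that could add to the ketene or to a carbene.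

Step 14
Reactants: 33 di-tert-butyl N-[(2S)-1-[2-(4,5-dimethoxy-2-methylnaphthalen-1-yl)-3-hydroxy-5-methoxyphenyl]propan-2-yl]imidodicarbonate
Product: 34 di-tert-butyl N-[(2S)-1-[2-(4,5-dimethoxy-2-methylnaphthalen-1-yl)-3,5-dimethoxyphenyl]propan-2-yl]imidodicarbonate
Conditions: MeI, K2CO3, DMF, rt to 40 °C
Reagents that add atoms: iodomethane, CI
Why: Williamson methylation of the hindered C6 phenol, the only acidic group present, under conditions to which the imidodicarbonate is stable.

Step 15
Reactants: 34 di-tert-butyl N-[(2S)-1-[2-(4,5-dimethoxy-2-methylnaphthalen-1-yl)-3,5-dimethoxyphenyl]propan-2-yl]imidodicarbonate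
Product: 36 N-[(2S)-1-[2-(4,5-dimethoxy-2-methylnaphthalen-1-yl)-3,5-dimethoxyphenyl]propan-2-yl]acetamide, via ammonium chloride 35 (not isolated)
Conditions: HCl (4 M in dioxane), rt; evaporation; Ac2O, Et3N, CH2Cl2, 0 °C to rt
Reagents that add atoms: acetic anhydride, CC(=O)OC(C)=O
Why: Acidolysis removes both Boc groups as 2-methylpropene and CO2, with chloride as counter-ion limiting tert-butylation of the electron-rich rings, and the liberated primary amine is N-acetylated once Et3N is added, the stereocentre taking no part.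

Step 16
Reactants: 36 N-[(2S)-1-[2-(4,5-dimethoxy-2-methylnaphthalen-1-yl)-3,5-dimethoxyphenyl]propan-2-yl]acetamide
Product: 38 O-methylancistrocladinine, (3S)-5-(4,5-dimethoxy-2-methylnaphthalen-1-yl)-6,8-dimethoxy-1,3-dimethyl-3,4-dihydroisoquinoline (both atropo-diastereomers), via imidoyl dichlorophosphate 37 (not isolated)
Conditions: POCl3, 2,4,6-collidine, MeCN, reflux; aq. NaHCO3
Reagents that add atoms: none
Why: Bischler–Napieralski cyclodehydration, in which the activated amide (imidoyl phosphate or nitrilium ion) attacks C8a, the only free position ortho to the side chain and one activated by the ortho C8 and para C6 methoxy groups, giving the C1=N bond directly and leaving C3 untouched.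

**Compound list**

1 | N,N-diethyl-2-methoxybenzamide | CCN(CC)C(=O)c1ccccc1OC | starting material
2 | 3-bromo-2-methylpropene | C=C(C)CBr | starting material
3 | N,N-diethyl-2-lithio-6-methoxybenzamide | [Li]c1cccc(OC)c1C(=O)N(CC)CC | intermediate (not isolated)
4 | [2-(diethylcarbamoyl)-3-methoxyphenyl]magnesium bromide | Br[Mg]c1cccc(OC)c1C(=O)N(CC)CC | intermediate (not isolated)
5 | N,N-diethyl-2-methoxy-6-(2-methylprop-2-en-1-yl)benzamide | CCN(CC)C(=O)c1c(CC(C)=C)cccc1OC | intermediate
6 | [1-[2-(diethylcarbamoyl)-3-methoxyphenyl]-2-methylprop-2-en-1-yl]lithium | [Li]C(C(C)=C)c1cccc(OC)c1C(=O)N(CC)CC | intermediate (not isolated)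
7 | 8-methoxy-3-methylnaphthalen-1(2H)-one | O=C1CC(C)=Cc2cccc(OC)c12 | intermediate (not isolated)
8 | 8-methoxy-3-methylnaphthalen-1-ol | Oc1cc(C)cc2cccc(OC)c12 | intermediate
9 | 1,8-dimethoxy-3-methylnaphthalene | COc1cc(C)cc2cccc(OC)c12 | intermediate
10 | 1-bromo-4,5-dimethoxy-2-methylnaphthalene | Brc1c(C)cc(OC)c2c(OC)cccc12 | intermediate
11 | (4,5-dimethoxy-2-methylnaphthalen-1-yl)lithium | [Li]c1c(C)cc(OC)c2c(OC)cccc12 | intermediate (not isolated)
12 | lithium (4,5-dimethoxy-2-methylnaphthalen-1-yl)(dimethylamino)methanolate | [Li]OC(N(C)C)c1c(C)cc(OC)c2c(OC)cccc12 | intermediate (not isolated)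
13 | 4,5-dimethoxy-2-methylnaphthalene-1-carbaldehyde | O=Cc1c(C)cc(OC)c2c(OC)cccc12 | intermediate
14 | (5S)-5-methylpyrrolidin-2-one | C[C@H]1CCC(=O)N1 | starting material
15 | tert-butyl (2S)-2-methyl-5-oxopyrrolidine-1-carboxylate | C[C@H]1CCC(=O)N1C(=O)OC(C)(C)C | intermediate
16 | lithium enolate of 15 | C[C@H]1CC=C(O[Li])N1C(=O)OC(C)(C)C | intermediate (not isolated)
17 | tert-butyl (5S)-3-[(4,5-dimethoxy-2-methylnaphthalen-1-yl)(hydroxy)methyl]-5-methyl-2-oxopyrrolidine-1-carboxylate (mixture at C3 and the carbinol carbon) | C[C@H]1CC(C(O)c2c(C)cc(OC)c3c(OC)cccc23)C(=O)N1C(=O)OC(C)(C)C | intermediate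
18 | methanesulfonate of 17 | C[C@H]1CC(C(OS(C)(=O)=O)c2c(C)cc(OC)c3c(OC)cccc23)C(=O)N1C(=O)OC(C)(C)C | intermediate (not isolated)
19 | tert-butyl (3E,5S)-3-[(4,5-dimethoxy-2-methylnaphthalen-1-yl)methylidene]-5-methyl-2-oxopyrrolidine-1-carboxylate | C[C@H]1C/C(=C\c2c(C)cc(OC)c3c(OC)cccc23)C(=O)N1C(=O)OC(C)(C)C | intermediate
20 | lithium alkoxide of the 2-hydroxy-2-methylpyrrolidine formed by addition of MeLi to 19 | C[C@H]1C/C(=C\c2c(C)cc(OC)c3c(OC)cccc23)C(C)(O[Li])N1C(=O)OC(C)(C)C | intermediate (not isolated)
21 | tert-butyl N-[(2S,4E)-4-acetyl-5-(4,5-dimethoxy-2-methylnaphthalen-1-yl)pent-4-en-2-yl]carbamate | CC(=O)/C(C[C@H](C)NC(=O)OC(C)(C)C)=C/c1c(C)cc(OC)c2c(OC)cccc12 | intermediate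
22 | di-tert-butyl N-[(2S,4E)-4-acetyl-5-(4,5-dimethoxy-2-methylnaphthalen-1-yl)pent-4-en-2-yl]imidodicarbonate | CC(=O)/C(C[C@H](C)N(C(=O)OC(C)(C)C)C(=O)OC(C)(C)C)=C/c1c(C)cc(OC)c2c(OC)cccc12 | intermediate
23 | 4,4,4-trifluoro-3-oxobutanoyl analogue of 22 (trifluoroacetyl diketone) | FC(F)(F)C(=O)CC(=O)/C(C[C@H](C)N(C(=O)OC(C)(C)C)C(=O)OC(C)(C)C)=C/c1c(C)cc(OC)c2c(OC)cccc12 | intermediate (not isolated)
24 | di-tert-butyl N-[(2S,4E)-4-(2-diazoacetyl)-5-(4,5-dimethoxy-2-methylnaphthalen-1-yl)pent-4-en-2-yl]imidodicarbonate | [N-]=[N+]=CC(=O)/C(C[C@H](C)N(C(=O)OC(C)(C)C)C(=O)OC(C)(C)C)=C/c1c(C)cc(OC)c2c(OC)cccc12 | intermediate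
25 | chloroacetaldehyde dimethyl acetal | COC(CCl)OC | starting material
26 | 1-chloro-2-methoxyethene | COC=CCl | intermediate (not isolated)
27 | sodium methoxyethynide | [Na]C#COC | intermediate (not isolated)
28 | methoxyethyne | COC#C | intermediate
29 | vinylketene from 24 | O=C=C/C(C[C@H](C)N(C(=O)OC(C)(C)C)C(=O)OC(C)(C)C)=C/c1c(C)cc(OC)c2c(OC)cccc12 | intermediate (not isolated)
30 | 4-alkenyl-3-methoxycyclobut-2-en-1-one (ring carbon C4 unassigned) | O=C1C=C(OC)C1/C(C[C@H](C)N(C(=O)OC(C)(C)C)C(=O)OC(C)(C)C)=C/c1c(C)cc(OC)c2c(OC)cccc12 | intermediate (not isolated)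
31 | dienylketene | O=C=C/C(OC)=C\C(C[C@H](C)N(C(=O)OC(C)(C)C)C(=O)OC(C)(C)C)=C\c1c(C)cc(OC)c2c(OC)cccc12 | intermediate (not isolated)
32 | 6-aryl-3-methoxycyclohexa-2,4-dien-1-one (C6 unassigned) | O=C1C=C(OC)C=C(C[C@H](C)N(C(=O)OC(C)(C)C)C(=O)OC(C)(C)C)C1c1c(C)cc(OC)c2c(OC)cccc12 | intermediate (not isolated)
33 | di-tert-butyl N-[(2S)-1-[2-(4,5-dimethoxy-2-methylnaphthalen-1-yl)-3-hydroxy-5-methoxyphenyl]propan-2-yl]imidodicarbonate | Oc1cc(OC)cc(C[C@H](C)N(C(=O)OC(C)(C)C)C(=O)OC(C)(C)C)c1-c1c(C)cc(OC)c2c(OC)cccc12 | intermediate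
34 | di-tert-butyl N-[(2S)-1-[2-(4,5-dimethoxy-2-methylnaphthalen-1-yl)-3,5-dimethoxyphenyl]propan-2-yl]imidodicarbonate | COc1cc(OC)cc(C[C@H](C)N(C(=O)OC(C)(C)C)C(=O)OC(C)(C)C)c1-c1c(C)cc(OC)c2c(OC)cccc12 | intermediate
35 | (2S)-1-[2-(4,5-dimethoxy-2-methylnaphthalen-1-yl)-3,5-dimethoxyphenyl]propan-2-aminium chloride | COc1cc(OC)cc(C[C@H](C)[NH3+])c1-c1c(C)cc(OC)c2c(OC)cccc12.[Cl-] | intermediate (not isolated)
36 | N-[(2S)-1-[2-(4,5-dimethoxy-2-methylnaphthalen-1-yl)-3,5-dimethoxyphenyl]propan-2-yl]acetamide | COc1cc(OC)cc(C[C@H](C)NC(C)=O)c1-c1c(C)cc(OC)c2c(OC)cccc12 | intermediate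
37 | imidoyl dichlorophosphate of 36 | COc1cc(OC)cc(C[C@H](C)N=C(C)OP(Cl)(Cl)=O)c1-c1c(C)cc(OC)c2c(OC)cccc12 | intermediate (not isolated)
38 | O-methylancistrocladinine | COc1cc(OC)c(-c2c(C)cc(OC)c3c(OC)cccc23)c2c1C(C)=N[C@@H](C)C2 | target

**Step count**

Total: 16 steps. Longest linear sequence: 14 steps (steps 1–5, 7–11 and 13–16, from compound 1).

**Steps most likely to fail**

1. Step 13. The ketene may be consumed by dimerization or by acylating the product phenol, the electrocyclic closure at the hindered alkene terminus may be slow, and light absorption by the naphthylidene chromophore may hold back the Wolff rearrangement.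
Fallback: a biaryl cross-coupling that sets out from 10 and comes back at 36. Miyaura borylation of 10 (bis(pinacolato)diboron, PdCl2(dppf), KOAc, dioxane, 90 °C) would give 2-(4,5-dimethoxy-2-methylnaphthalen-1-yl)-4,4,5,5-tetramethyl-1,3,2-dioxaborolane F1. Separately, purchased 3,5-dimethoxyphenylmagnesium chloride would open purchased tert-butyl (2S)-2-methylaziridine-1-carboxylate at its CH2 carbon (CuI cat., THF, −30 °C to rt) to give tert-butyl N-[(2S)-1-(3,5-dimethoxyphenyl)propan-2-yl]carbamate F2. NBS in MeCN at 0 °C would brominate the position between the side chain and a methoxy group, giving tert-butyl N-[(2S)-1-(2-bromo-3,5-dimethoxyphenyl)propan-2-yl]carbamate F3. Suzuki–Miyaura coupling of F1 with F3 (Pd(OAc)2, SPhos, K3PO4, toluene/H2O, 100 °C) would give tert-butyl N-[(2S)-1-[2-(4,5-dimethoxy-2-methylnaphthalen-1-yl)-3,5-dimethoxyphenyl]propan-2-yl]carbamate F4, which under the conditions of step 15 is converted into 36.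

2. Step 9. Chemoselectivity may be lost through conjugate addition, attack at the carbamate carbonyl, or a second addition after premature ring opening.
Fallback: a Weinreb ketone synthesis that sets out from 19 and comes back at 21. Hydrolytic ring opening (LiOH, THF/H2O, 0 °C) would give (2E,4S)-4-[(tert-butoxycarbonyl)amino]-2-[(4,5-dimethoxy-2-methylnaphthalen-1-yl)methylidene]pentanoic acid F5. Amide coupling with N,O-dimethylhydroxylamine hydrochloride (EDC·HCl, HOBt, i-Pr2NEt, CH2Cl2) would give tert-butyl N-[(2S,4E)-5-(4,5-dimethoxy-2-methylnaphthalen-1-yl)-4-[methoxy(methyl)carbamoyl]pent-4-en-2-yl]carbamate F6, and MeMgBr (2.5 equiv, THF, 0 °C) would convert it into 21 through the chelated adduct, which cannot add twice.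

3. Step 11. Acylation of the enolate may be incomplete or misdirected, and the base may cause migration or loss of a Boc group before diazo transfer.
Fallback: acylation of diazomethane, which sets out from 19 and comes back at 24. Methanolysis of the lactam (NaOMe cat., MeOH, 0 °C) would give methyl (2E,4S)-4-[(tert-butoxycarbonyl)amino]-2-[(4,5-dimethoxy-2-methylnaphthalen-1-yl)methylidene]pentanoate F7. Boc2O and DMAP in MeCN would give methyl (2E,4S)-4-[bis(tert-butoxycarbonyl)amino]-2-[(4,5-dimethoxy-2-methylnaphthalen-1-yl)methylidene]pentanoate F8, and LiOH in THF/MeOH/H2O would give (2E,4S)-4-[bis(tert-butoxycarbonyl)amino]-2-[(4,5-dimethoxy-2-methylnaphthalen-1-yl)methylidene]pentanoic acid F9. Activation with isobutyl chloroformate and N-methylmorpholine (THF, −15 °C) would give the isobutyl carbonic mixed anhydride F10, which is treated in the same flask with ethereal diazomethane at 0 °C (kept cold and short to limit dipolar addition to the alkene) to give 24.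

**Further compounds**

F1 | step 13 | 2-(4,5-dimethoxy-2-methylnaphthalen-1-yl)-4,4,5,5-tetramethyl-1,3,2-dioxaborolane | CC1(C)OB(OC1(C)C)c1c(C)cc(OC)c2c(OC)cccc12
F2 | step 13 | tert-butyl N-[(2S)-1-(3,5-dimethoxyphenyl)propan-2-yl]carbamate | COc1cc(OC)cc(C[C@H](C)NC(=O)OC(C)(C)C)c1
F3 | step 13 | tert-butyl N-[(2S)-1-(2-bromo-3,5-dimethoxyphenyl)propan-2-yl]carbamate | COc1cc(OC)cc(C[C@H](C)NC(=O)OC(C)(C)C)c1Br
F4 | step 13 | tert-butyl N-[(2S)-1-[2-(4,5-dimethoxy-2-methylnaphthalen-1-yl)-3,5-dimethoxyphenyl]propan-2-yl]carbamate | COc1cc(OC)cc(C[C@H](C)NC(=O)OC(C)(C)C)c1-c1c(C)cc(OC)c2c(OC)cccc12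
F5 | step 9 | (2E,4S)-4-[(tert-butoxycarbonyl)amino]-2-[(4,5-dimethoxy-2-methylnaphthalen-1-yl)methylidene]pentanoic acid | OC(=O)/C(C[C@H](C)NC(=O)OC(C)(C)C)=C/c1c(C)cc(OC)c2c(OC)cccc12
F6 | step 9 | tert-butyl N-[(2S,4E)-5-(4,5-dimethoxy-2-methylnaphthalen-1-yl)-4-[methoxy(methyl)carbamoyl]pent-4-en-2-yl]carbamate | CON(C)C(=O)/C(C[C@H](C)NC(=O)OC(C)(C)C)=C/c1c(C)cc(OC)c2c(OC)cccc12
F7 | step 11 | methyl (2E,4S)-4-[(tert-butoxycarbonyl)amino]-2-[(4,5-dimethoxy-2-methylnaphthalen-1-yl)methylidene]pentanoate | COC(=O)/C(C[C@H](C)NC(=O)OC(C)(C)C)=C/c1c(C)cc(OC)c2c(OC)cccc12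
F8 | step 11 | methyl (2E,4S)-4-[bis(tert-butoxycarbonyl)amino]-2-[(4,5-dimethoxy-2-methylnaphthalen-1-yl)methylidene]pentanoate | COC(=O)/C(C[C@H](C)N(C(=O)OC(C)(C)C)C(=O)OC(C)(C)C)=C/c1c(C)cc(OC)c2c(OC)cccc12
F9 | step 11 | (2E,4S)-4-[bis(tert-butoxycarbonyl)amino]-2-[(4,5-dimethoxy-2-methylnaphthalen-1-yl)methylidene]pentanoic acid | OC(=O)/C(C[C@H](C)N(C(=O)OC(C)(C)C)C(=O)OC(C)(C)C)=C/c1c(C)cc(OC)c2c(OC)cccc12
F10 | step 11 | isobutyl carbonic mixed anhydride of F9 | CC(C)COC(=O)OC(=O)/C(C[C@H](C)N(C(=O)OC(C)(C)C)C(=O)OC(C)(C)C)=C/c1c(C)cc(OC)c2c(OC)cccc12
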